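If I want to know how much target this flask can hold at its best, I first ask how much reagent it offers each starting material. I fold the charges into one number, the offer ratio x, which for the flask is 1.30: reagent in the second phase charged over starting material charged. Equal charges make x one, the zero of my scale, and the flask stands above it, so starting material is the limiting reagent by charge.

| flask | starting material | reagent in the second phase | remark | time | volume of the second phase over the first |
|---|---|---|---|---|---|
| ochre | 0.56 M | 0.36 M | run made earlier |  |  |
| teal | 0.56 M | 0.55 M | run made earlier |  |  |
| violet | 0.84 M | 0.728 M | run made earlier |  |  |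
| flask | 0.56 M | 0.728 M |  | 15 d | 2.0 |

| run | time / d | target / % | starting material / % |
|---|---|---|---|
| ochre | 0.208 | 3.8 | 94.2 |
| ochre | 0.500 | 9.3 | 80.4 |
| ochre | 1.04 | 10.2 | 60.5 |
| ochre | 2.50 | 6.3 | 36.0 |
| ochre | 6.00 | 2.8 | 21.2 |
| ochre | 15.0 | 0.5 | 15.1 |
| teal | 0.208 | 5.7 | 92.1 |
| teal | 0.500 | 12.5 | 73.2 |
| teal | 1.04 | 13.2 | 48.1 |
| teal | 2.50 | 9.2 | 23.5 |
| teal | 6.00 | 4.2 | 10.4 |
| teal | 15.0 | 1.8 | 4.6 |
| violet | 0.208 | 7.0 | 89.5 |
| violet | 0.625 | 11.7 | 60.1 |
| violet | 1.67 | 8.2 | 28.7 |
| violet | 5.00 | 3.6 | 9.9 |
| violet | 15.0 | 1.2 | 4.2 |

(each reading ± 0.3 percentage points)

- in the second phase: reagent in the second phase; everything else is in the first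
- charges count per volume of the first phase; a concentration in a rate is the amount of a species over the volume of its own phase; every rate counts per litre of the first phase
- the earlier runs hold the two phases in the same ratio of volumes as the flask asked about
- a reading or a percentage of target counts all its forms, free or not

- time, not beyond 15 d, at which the flask holds most target
- the amount of target, in percent of the starting material charged, at that time
- earliest time at which at least nineteen twentieths of that best amount are there, in d
- latest time at which they still are, in d

Teal, at x = 0.982, sits close to that zero, and its highest target reading is 13.2%. Ochre, at x = 0.643, reaches 10.2%. These are readings with their scatter, and a true top may fall between samples. My rule is the straight line through these two points. Is one number enough? Violet has a larger charge of starting material than teal, and the line at its x of 0.867 gives 12.2% against a reading of 11.7%, taken from samples further apart, so for height it passes on this one run. For time I do not use x but turn to teal, which has the flask's charge of starting material and reads high from 0.500 d to 1.04 d. For the flask I commit to a best of 16.0%, at a time inside that interval.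

The forecast says 17.5% at 0.7 d, held within the asked share from 0.52 d to 0.92 d, which is higher than my figure, and it adds that "this stays an extrapolation". The flask gives 16.4% at 0.768 d, held within that share from 0.545 d to 1.10 d.

    2 reagent in the reaction phase → self-condensation product (k = 0.00167 M⁻¹ min⁻¹)
    crystals ⇌ target, rate k2*(cs2 - [target]) while solid is left; crystals form when [target] > cs2 (solubility = 0.120 M, k = 0.00885 min⁻¹)
    starting material + reagent in the reaction phase → target (k = 0.00253 M⁻¹ min⁻¹)
    starting material + target → side product (k = 0.00271 M⁻¹ min⁻¹)
    reagent in the reaction phase ⇌ reagent in the second phase, rate k5*([reagent in the reaction phase] - [reagent in the second phase]/K5) per volume of the first phase (partition coefficient = 0.450, kL = 0.00177 min⁻¹)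
    reagent in the reaction phase + target → over-reacted product (k = 0.00294 M⁻¹ min⁻¹)

At x = 1.30 my line stood 0.40 percentage points below the flask. A neighbouring flask is like the flask but charged with 2.2 M of starting material, which puts its x at 0.331, below every earlier run. The same line gives 7.44% for that neighbour, and its best is less than that, at 4.22%.

The readings stem from a simulated flask for substances that don't exist; scatter was added.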